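**Retrosynthetic overview**

1. Numbering (germacranolide): C1 furanone C=O, C2=C3, ether bridge C3–O–C10, C4(C15H2OAc)=C5, C6–O/C7–C11(=C13H2)–C12 lactone, C8 (O-methacrylate), C9, C10 (C14H3).
2. Endgame: target ⇐ α-methylene lactone unmasked from a β-sulfonyl lactone and C8 acylated ⇐ C8 alcohol ⇐ C8 ketone ⇐ C8=CH2 (Lemieux–Johnson) and furanone C2=C3 (Saegusa–Ito) ⇐ bridged ketone 26.
3. Key disconnection: 26 ⇐ diazoketone 24. A copper carbenoid at C10 is captured by the oxocene oxygen, and the oxonium ylide undergoes a [2,3] shift of its O–CH2–C8(=CH2) unit. The eight-membered oxocene grows by one atom to the nine-membered oxacycle, while the furanone ring and the ten-membered carbocycle close and C10 is set.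
4. 24 ⇐ oxocene 21 (RCM, C4=C5) ⇐ ether 20 ⇐ aldol fragment 7 (C1–C4, C15) + lactone allyl bromide 19 (C5–C9, C11–C13, from (S)-hydroxymethylbutenolide). Ring order: γ-lactone (chiral pool) → oxocene → furanone, nine-membered oxacycle and ten-membered carbocycle together.
5. Enabling feature: the ether oxygen of the nine-membered ring lies between C3 and C10; C10 is α to the C1 ketone (a diazoketone carbon) and bonded to C9H2–C8(–O). An O–CH2–C(=CH2) allyl ether in an eight-membered ring can therefore pass its methylene terminus to C10 through a five-membered oxonium ylide, and the exocyclic alkene left at C8 is the latent C8–O.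

Key step: step 16

Remark: C11 (lactone α-carbon) is carried as an epimer mixture from 12 to 32 and is left undefined in the SMILES; it becomes sp2 in step 21.
Remark: in 19–25 the O–CH2 carbon on C8 ends as the exocyclic methylene of 26, and the exocyclic methylene of 19–25 becomes C9.

**Route**

Step 1
Reactants: 1 2-methylidenepropane-1,3-diol
Product: 2 2-(hydroxymethyl)prop-2-en-1-yl acetate
Conditions: vinyl acetate (1.1 equiv), Novozym 435, MTBE, rt
Reagents that add atoms: vinyl acetate, CC(=O)OC=C
Why: Lipase-catalysed irreversible transesterification of the symmetric diol should stop at the monoacetate, which places the C15 acetate of the target at the outset; no stereocenter is formed.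

Step 2
Reactants: 2 2-(hydroxymethyl)prop-2-en-1-yl acetate
Product: 3 2-formylprop-2-en-1-yl acetate
Conditions: MnO2 (10 equiv), CH2Cl2, rt; filtered and used at once
Reagents that add atoms: none
Why: MnO2 oxidation of a primary allylic alcohol should give the enal without touching the acetate.

Step 3
Reactants: 4 tert-butyl acetate
Product: 5 1-(tert-butoxy)-1-(trimethylsilyloxy)ethene
Conditions: LDA, THF, −78 °C; TMSCl, −78 °C → rt; distillation
Reagents that add atoms: chlorotrimethylsilane, C[Si](C)(C)Cl
Why: O-silylation of the lithium ester enolate is the standard preparation of a ketene silyl acetal.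

Step 4
Reactants: 3 2-formylprop-2-en-1-yl acetate; 5 1-(tert-butoxy)-1-(trimethylsilyloxy)ethene
Product: 7 tert-butyl (3R)-5-acetoxy-3-hydroxy-4-methylidenepentanoate, via silyl ether 6 (not isolated)
Conditions: Ti(IV) complex of a tridentate BINOL-derived Schiff-base ligand with 3,5-di-tert-butylsalicylate (3 mol%; ligand antipode for Re-face attack), Et2O, −10 °C; then 1 M HCl, THF, 0 °C
Reagents that add atoms: none
Why: A catalytic enantioselective Mukaiyama acetate aldol should add 1,2 to the 2-substituted enal; the chiral Ti complex exposes the Re face of the aldehyde (O > C4 > H), which sets C3 as R.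

Step 5
Reactants: 8 (5S)-5-(hydroxymethyl)furan-2(5H)-one
Product: 9 (5S)-5-{[(tert-butyldimethylsilyl)oxy]methyl}furan-2(5H)-one
Conditions: TBSCl, imidazole, DMF, 0 °C → rt
Reagents that add atoms: tert-butyldimethylsilyl chloride, CC(C)(C)[Si](C)(C)Cl
Why: Standard silylation of the primary alcohol; the stereocenter (future C6) is untouched.

Step 6
Reactants: 9 (5S)-5-{[(tert-butyldimethylsilyl)oxy]methyl}furan-2(5H)-one; 10 2-bromo-3-(trimethylsilyl)prop-1-ene
Product: 12 (4R,5S)-5-{[(tert-butyldimethylsilyl)oxy]methyl}-3-[(dimethylamino)methyl]-4-[3-(trimethylsilyl)prop-1-en-2-yl]oxolan-2-one, via silyl ketene acetal 11 (not isolated)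
Conditions: 10, Mg, THF, rt; then 9, CuBr·SMe2 (10 mol%), TMSCl, THF, −78 °C; then CH2=NMe2+ I−, CH2Cl2, −78 °C → rt; NaHCO3 work-up
Reagents that add atoms: dimethyl(methylidene)ammonium iodide (Eschenmoser's salt), C=[N+](C)C.[I-]
Why: Copper-catalysed conjugate addition of the alkenyl Grignard reagent should occur anti to the C6 silyloxymethyl group and set C7 (trans-lactone), and Mannich trapping of the ketene silyl acetal brings in C13; the allylsilane is far less nucleophilic than the ketene acetal.

Step 7
Reactants: 12 (4R,5S)-silyl ether Mannich base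
Product: 13 (4R,5S)-3-[(dimethylamino)methyl]-5-(hydroxymethyl)-4-[3-(trimethylsilyl)prop-1-en-2-yl]oxolan-2-one
Conditions: AcOH/THF/H2O 3:1:1, rt; NaHCO3 work-up
Reagents that add atoms: none
Why: Mild acidic desilylation of the primary TBS ether should spare the allylsilane, the lactone and the protonated amine.

Step 8
Reactants: 13 (4R,5S)-hydroxymethyl lactone
Product: 14 (2S,3R)-4-[(dimethylamino)methyl]-5-oxo-3-[3-(trimethylsilyl)prop-1-en-2-yl]oxolane-2-carbaldehyde
Conditions: Dess–Martin periodinane, CH2Cl2, 0 °C → rt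
Reagents that add atoms: none
Why: Dess–Martin oxidation gives the aldehyde under near-neutral conditions that should not epimerise C6.

Step 9
Reactants: 14 (2S,3R)-lactone aldehyde
Product: 15 (4R,5R)-3-[(dimethylamino)methyl]-5-ethenyl-4-[3-(trimethylsilyl)prop-1-en-2-yl]oxolan-2-one
Conditions: Ph3PCH3Br, KHMDS, THF, −78 → 0 °C
Reagents that add atoms: methyltriphenylphosphonium bromide, C[P+](c1ccccc1)(c1ccccc1)c1ccccc1.[Br-]
Why: Wittig methylenation at low temperature should convert the aldehyde into the C5 vinyl group needed for ring closure; the β-amino lactone has no good leaving group for the basic ylide to expel.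

Step 10
Reactants: 15 (4R,5R)-vinyl lactone Mannich base
Product: 18 (4R,5R)-5-ethenyl-3-[(phenylsulfonyl)methyl]-4-[3-(trimethylsilyl)prop-1-en-2-yl]oxolan-2-one, via ammonium iodide 16 (not isolated), via methylene lactone 17 (not isolated)
Conditions: MeI, CH2Cl2, rt; then PhSO2Na (2 equiv), iPr2NEt (cat.), DMF, rt
Reagents that add atoms: sodium benzenesulfinate, [Na+].[O-]S(=O)c1ccccc1
Why: Quaternisation, E1cB loss of trimethylamine and sulfa-Michael addition of sulfinate should store the α-methylene lactone as a β-sulfonyl lactone, which is inert to diazoalkanes, carbenoids and hydrides and is released by base at the end.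

Step 11
Reactants: 18 (4R,5R)-sulfonyl lactone allylsilane
Product: 19 (4R,5R)-4-(3-bromoprop-1-en-2-yl)-5-ethenyl-3-[(phenylsulfonyl)methyl]oxolan-2-one
Conditions: NBS, propylene oxide, CH2Cl2, −78 °C
Reagents that add atoms: N-bromosuccinimide, O=C1CCC(=O)N1Br
Why: SE2′ bromodesilylation should take place at the allylsilane, the most nucleophilic alkene; the allyl transposition is without consequence because the 2-substituted allyl unit is constitutionally symmetric.

Step 12
Reactants: 7 tert-butyl (3R)-5-acetoxy-3-hydroxy-4-methylidenepentanoate; 19 (4R,5R)-lactone allyl bromide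
Product: 20 tert-butyl (3R)-5-acetoxy-3-({2-[(2R,3R)-2-ethenyl-5-oxo-4-[(phenylsulfonyl)methyl]oxolan-3-yl]prop-2-en-1-yl}oxy)-4-methylidenepentanoate
Conditions: AgOTf, 2,6-di-tert-butyl-4-methylpyridine, 4 Å MS, CH2Cl2, 0 °C → rt, dark
Reagents that add atoms: none
Why: Silver-promoted Williamson-type etherification is non-basic, so the β-hydroxy ester should not undergo retro-aldol or elimination; SN2 and SN2′ attack give the same ether and no stereocenter is touched.

Step 13
Reactants: 20 diene ether
Product: 21 oxocene ester: eight-membered ring O–CH2–C8(=CH2)–C7–C6–C5=C4(CH2OAc)–C3(CH2CO2tBu), (3R,6R,7R), Z-C4=C5, trans-fused at C6–C7 to the 11-[(phenylsulfonyl)methyl] γ-lactone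
Conditions: second-generation Hoveyda–Grubbs catalyst (10 mol%), toluene (2 mM), 80 °C
Reagents that add atoms: none
Why: Ring-closing metathesis should start at the monosubstituted C5 vinyl group and close onto the C4 methylene; the eight-membered ring can only hold the Z-alkene, and closure onto the C8 methylene would need a four-membered ring.

Step 14
Reactants: 21 oxocene tert-butyl ester
Product: 22 oxocene acid (C3–CH2CO2H; otherwise as 21)
Conditions: TFA/CH2Cl2 1:4, 0 °C
Reagents that add atoms: none
Why: Acidolysis of the tert-butyl ester frees the acid while the acetate, lactone and sulfone should survive.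

Step 15
Reactants: 22 oxocene acid
Product: 24 diazoketone: oxocene of 21 with C3–CH2–C(=O)–C(=N2)–CH3 side chain, (3R,6R,7R), via acid chloride 23 (not isolated)
Conditions: (COCl)2, DMF (cat.), CH2Cl2, 0 °C; evaporate; CH3CHN2 (3 equiv, ethereal, from N-ethyl-N-nitrosourea/KOH), −40 → 0 °C
Reagents that add atoms: diazoethane, CC=[N+]=[N-]
Why: Arndt–Eistert-type acylation of diazoethane by the acid chloride should give the α-methyl diazoketone, the second equivalent removing HCl; no acrylate is present for dipolar cycloaddition, and the remaining alkenes are unactivated.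

Step 16
Reactants: 24 diazoketone
Product: 26 bridged ketone: 11-oxabicyclo[6.2.1]undecane core (ten-membered carbocycle C1–C10, O between C3 and C10), C1 ketone, C3–H and C10–CH3 exo, Z-C4(CH2OAc)=C5, C8 exocyclic methylene, trans-6,12-lactone with C11–CH2SO2Ph, (3R,6R,7R,10R), via oxonium ylide 25 (not isolated)
Conditions: Cu(hfacac)2 (5 mol%), CH2Cl2 (0.01 M), reflux, slow addition of 24
Reagents that add atoms: none
Why: Cu(hfacac)2 should turn the diazoketone into an electrophilic copper carbenoid at C10 that is captured by the ring oxygen to form the five-membered oxonium ylide 25 (O–C10 bond, the future furanone ring); a suprafacial [2,3]-sigmatropic shift through the O–CH2–C8(=CH2) unit then bonds C10 to the exocyclic methylene carbon and breaks the O–CH2 bond, which expands the eight-membered oxocene to the nine-membered oxacycle and closes the ten-membered carbocycle in the same event. The closest known reaction type is the copper-catalysed oxonium ylide formation/[2,3]-rearrangement of diazoketones tethered to cyclic allylic ethers, which gives bridged oxabicyclo[6.2.1]undecenones, together with the Stevens [1,2]-ring expansion of cyclic ethers to oxygen-bridged carbocycles; because the 2-substituted allyl unit is constitutionally symmetric, a [1,2]-shift would give the same product. C10 is the only new stereocenter: the one-atom oxygen bridge can only span C3 and C10 cis, so the (3R) center of the oxocene dictates (10R), with the methyl group exo. The step needs ylide formation to outrun 1,2-hydride migration from the carbenoid methyl group and cyclopropanation of C4=C5; the strongly electrophilic catalyst, the five-membered O-capture and the hindered, trisubstituted C4=C5 alkene with three allylic oxygens should secure this. A [2,3] shift through the other allylic arm (C3–C4=C5) is barred because C3 lies inside the ylide ring.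

Step 17
Reactants: 26 bridged ketone
Product: 28 (6R,7R,10R)-3(2H)-furanone (C2=C3; otherwise as 26), via silyl enol ether 27 (not isolated)
Conditions: TMSOTf (1.3 equiv), Et3N (2 equiv), CH2Cl2, 0 °C; then Pd(OAc)2 (1.1 equiv), MeCN, rt
Reagents that add atoms: none
Why: Saegusa–Ito oxidation: the ketone is enolisable only toward C2, and β-hydride elimination of C3–H should give the vinylogous ester; this erases C3 after it has passed its chirality to C10.

Step 18
Reactants: 28 furanone with C8=CH2
Product: 30 C8 ketone (6R,7S,10R; the change at C7 is a CIP priority change only), via vicinal diol 29 (not isolated)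
Conditions: OsO4 (2 mol%), NaIO4 (4 equiv), 2,6-lutidine, dioxane/H2O 3:1, rt
Reagents that add atoms: sodium periodate (terminal oxidant; oxygen delivered through OsO4), [Na+].[O-]I(=O)(=O)=O
Why: Lemieux–Johnson oxidation: osmylation should prefer the unhindered exocyclic 1,1-disubstituted alkene over the hindered push–pull furanone alkene and the trisubstituted C4=C5 with its three allylic oxygens; the near-neutral cleavage suits the β-acyloxy ketone.

Step 19
Reactants: 30 C8 ketone
Product: 31 (6R,7R,8S,10R)-C8 alcohol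
Conditions: (R)-2-methyl-CBS-oxazaborolidine (0.5 equiv), catecholborane (1.5 equiv), toluene/CH2Cl2, −78 °C; MeOH, then pH 7 buffer
Reagents that add atoms: none
Why: Corey–Bakshi–Shibata reduction: with the α-branched C7 side as the large group, the (R)-oxazaborolidine should deliver hydride to give the (8S)-alcohol; catecholborane at −78 °C spares the vinylogous ester, the esters and the lactone.

Step 20
Reactants: 31 C8 alcohol
Product: 32 (6R,7R,8S,10R)-8-O-methacrylate
Conditions: methacryloyl chloride (2 equiv), Et3N (3 equiv), DMAP (0.1 equiv), CH2Cl2, 0 °C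
Reagents that add atoms: methacryloyl chloride, C=C(C)C(=O)Cl
Why: DMAP-catalysed acylation of the secondary alcohol proceeds with retention at C8; acylating immediately avoids translactonisation to the 8,12-olide.

Step 21
Reactants: 32 8-O-methacrylate β-sulfonyl lactone
Product: 33 target CNP0179932.1, (6R,7R,8S,10R)
Conditions: DBU (1.5 equiv), CH2Cl2, 0 °C → rt
Reagents that add atoms: none
Why: E1cB elimination of benzenesulfinate (retro-sulfa-Michael) should release the α-methylene lactone; acetate, methacrylate and the non-enolisable furanone tolerate DBU in an aprotic solvent.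

**Compound list**

1 | 2-methylidenepropane-1,3-diol | C=C(CO)CO | starting material
2 | 2-(hydroxymethyl)prop-2-en-1-yl acetate | CC(=O)OCC(=C)CO | intermediate
3 | 2-formylprop-2-en-1-yl acetate | CC(=O)OCC(=C)C=O | intermediate
4 | tert-butyl acetate | CC(=O)OC(C)(C)C | starting material
5 | 1-(tert-butoxy)-1-(trimethylsilyloxy)ethene | C=C(OC(C)(C)C)O[Si](C)(C)C | intermediate
6 | tert-butyl (3R)-5-acetoxy-4-methylidene-3-(trimethylsilyloxy)pentanoate | C[Si](C)(C)O[C@H](CC(=O)OC(C)(C)C)C(=C)COC(C)=O | intermediate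
7 | tert-butyl (3R)-5-acetoxy-3-hydroxy-4-methylidenepentanoate | O[C@H](CC(=O)OC(C)(C)C)C(=C)COC(C)=O | intermediate
8 | (5S)-5-(hydroxymethyl)furan-2(5H)-one | OC[C@H]1OC(=O)C=C1 | starting material
9 | (5S)-5-{[(tert-butyldimethylsilyl)oxy]methyl}furan-2(5H)-one | CC(C)(C)[Si](C)(C)OC[C@H]1OC(=O)C=C1 | intermediate
10 | 2-bromo-3-(trimethylsilyl)prop-1-ene | C=C(Br)C[Si](C)(C)C | starting material
11 | (2S,3R)-2-{[(tert-butyldimethylsilyl)oxy]methyl}-5-(trimethylsilyloxy)-3-[3-(trimethylsilyl)prop-1-en-2-yl]-2,3-dihydrofuran | CC(C)(C)[Si](C)(C)OC[C@H]1OC(O[Si](C)(C)C)=C[C@@H]1C(=C)C[Si](C)(C)C | intermediate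
12 | (4R,5S)-5-{[(tert-butyldimethylsilyl)oxy]methyl}-3-[(dimethylamino)methyl]-4-[3-(trimethylsilyl)prop-1-en-2-yl]oxolan-2-one | CC(C)(C)[Si](C)(C)OC[C@H]1OC(=O)C(CN(C)C)[C@@H]1C(=C)C[Si](C)(C)C | intermediate
13 | (4R,5S)-3-[(dimethylamino)methyl]-5-(hydroxymethyl)-4-[3-(trimethylsilyl)prop-1-en-2-yl]oxolan-2-one | OC[C@H]1OC(=O)C(CN(C)C)[C@@H]1C(=C)C[Si](C)(C)C | intermediate
14 | (2S,3R)-4-[(dimethylamino)methyl]-5-oxo-3-[3-(trimethylsilyl)prop-1-en-2-yl]oxolane-2-carbaldehyde | O=C[C@H]1OC(=O)C(CN(C)C)[C@@H]1C(=C)C[Si](C)(C)C | intermediate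
15 | (4R,5R)-3-[(dimethylamino)methyl]-5-ethenyl-4-[3-(trimethylsilyl)prop-1-en-2-yl]oxolan-2-one | C=C[C@H]1OC(=O)C(CN(C)C)[C@@H]1C(=C)C[Si](C)(C)C | intermediate
16 | trimethylammonium iodide of 15 | C=C[C@H]1OC(=O)C(C[N+](C)(C)C)[C@@H]1C(=C)C[Si](C)(C)C.[I-] | intermediate
17 | (4R,5R)-5-ethenyl-3-methylidene-4-[3-(trimethylsilyl)prop-1-en-2-yl]oxolan-2-one | C=C[C@H]1OC(=O)C(=C)[C@@H]1C(=C)C[Si](C)(C)C | intermediate
18 | (4R,5R)-5-ethenyl-3-[(phenylsulfonyl)methyl]-4-[3-(trimethylsilyl)prop-1-en-2-yl]oxolan-2-one | C=C[C@H]1OC(=O)C(CS(=O)(=O)c2ccccc2)[C@@H]1C(=C)C[Si](C)(C)C | intermediate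
19 | (4R,5R)-4-(3-bromoprop-1-en-2-yl)-5-ethenyl-3-[(phenylsulfonyl)methyl]oxolan-2-one | C=C[C@H]1OC(=O)C(CS(=O)(=O)c2ccccc2)[C@@H]1C(=C)CBr | intermediate
20 | tert-butyl (3R)-5-acetoxy-3-({2-[(2R,3R)-2-ethenyl-5-oxo-4-[(phenylsulfonyl)methyl]oxolan-3-yl]prop-2-en-1-yl}oxy)-4-methylidenepentanoate | C=C[C@H]1OC(=O)C(CS(=O)(=O)c2ccccc2)[C@@H]1C(=C)CO[C@H](CC(=O)OC(C)(C)C)C(=C)COC(C)=O | intermediate
21 | (3R,6R,7R)-oxocene tert-butyl ester (3-methylidene oxocene, Z-C4=C5, trans-fused sulfonylmethyl γ-lactone) | C=C1CO[C@H](CC(=O)OC(C)(C)C)/C(COC(C)=O)=C\[C@H]2OC(=O)C(CS(=O)(=O)c3ccccc3)[C@H]12 | intermediate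
22 | (3R,6R,7R)-oxocene acid | C=C1CO[C@H](CC(=O)O)/C(COC(C)=O)=C\[C@H]2OC(=O)C(CS(=O)(=O)c3ccccc3)[C@H]12 | intermediate
23 | (3R,6R,7R)-oxocene acid chloride | C=C1CO[C@H](CC(=O)Cl)/C(COC(C)=O)=C\[C@H]2OC(=O)C(CS(=O)(=O)c3ccccc3)[C@H]12 | intermediate
24 | (3R,6R,7R)-oxocene 3-diazobutan-2-one (C3–CH2–CO–C(N2)–CH3) | C=C1CO[C@H](CC(=O)C(C)=[N+]=[N-])/C(COC(C)=O)=C\[C@H]2OC(=O)C(CS(=O)(=O)c3ccccc3)[C@H]12 | intermediate
25 | bicyclic oxonium ylide (O+ bonded to C3, C10 and the O–CH2 carbon; carbanion at C10) | C=C1C[O+]2[C@H](CC(=O)[C-]2C)/C(COC(C)=O)=C\[C@H]3OC(=O)C(CS(=O)(=O)c4ccccc4)[C@H]13 | intermediate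
26 | (3R,6R,7R,10R)-bridged ketone (11-oxabicyclo[6.2.1] core, C8=CH2) | C=C1C[C@@]2(C)O[C@H](CC2=O)/C(COC(C)=O)=C\[C@H]2OC(=O)C(CS(=O)(=O)c3ccccc3)[C@H]12 | intermediate
27 | trimethylsilyl enol ether of 26 (C1(OTMS)=C2) | C=C1C[C@@]2(C)O[C@H](C=C2O[Si](C)(C)C)/C(COC(C)=O)=C\[C@H]2OC(=O)C(CS(=O)(=O)c3ccccc3)[C@H]12 | intermediate
28 | (6R,7R,10R)-3(2H)-furanone with C8=CH2 | C=C1C[C@@]2(C)OC(=CC2=O)/C(COC(C)=O)=C\[C@H]2OC(=O)C(CS(=O)(=O)c3ccccc3)[C@H]12 | intermediate
29 | C8 tertiary alcohol with C8–CH2OH (vicinal diol, C8 epimers) | OCC1(O)C[C@@]2(C)OC(=CC2=O)/C(COC(C)=O)=C\[C@H]2OC(=O)C(CS(=O)(=O)c3ccccc3)[C@H]12 | intermediate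
30 | C8 ketone (6R,7S,10R) | O=C1C[C@@]2(C)OC(=CC2=O)/C(COC(C)=O)=C\[C@H]2OC(=O)C(CS(=O)(=O)c3ccccc3)[C@H]12 | intermediate
31 | (6R,7R,8S,10R)-C8 alcohol | O[C@H]1C[C@@]2(C)OC(=CC2=O)/C(COC(C)=O)=C\[C@H]2OC(=O)C(CS(=O)(=O)c3ccccc3)[C@H]12 | intermediate
32 | (6R,7R,8S,10R)-8-O-methacrylate β-sulfonyl lactone | C=C(C)C(=O)O[C@H]1C[C@@]2(C)OC(=CC2=O)/C(COC(C)=O)=C\[C@H]2OC(=O)C(CS(=O)(=O)c3ccccc3)[C@H]12 | intermediate
33 | CNP0179932.1, (6R,7R,8S,10R) | C=C(C)C(=O)O[C@H]1C[C@@]2(C)OC(=CC2=O)/C(COC(C)=O)=C\[C@H]2OC(=O)C(=C)[C@H]12 | target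

**Step count and risks**

Total step count: 21. Longest linear sequence: 17 steps (8 → 33, steps 5–21).

Step 16 (key step). In the α-methyl copper carbenoid, 1,2-hydride migration to a vinyl ketone or cyclopropanation of C4=C5 may outrun oxonium ylide formation. The fallback sets out from acid 22 through acid chloride 23 and moves the C14 methyl group from the carbenoid to a late enolate alkylation. Diazomethane at 0 °C should give the terminal diazoketone F1. Cu(hfacac)2 in refluxing CH2Cl2 should give, through the oxonium ylide F2 and the same [2,3] shift, the bridged ketone with C10–H, F3. TMSOTf/Et3N should give the silyl enol ether F4, and Pd(OAc)2 in MeCN the 2H-furanone F5. LiHMDS (1.0 equiv), THF, −78 °C, then MeI should methylate the most acidic position, the C10–H α to the furanone carbonyl, on the only open (exo) face. The fallback comes back to the route at 28.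

Step 19. The conformational bias of the medium-ring ketone may override the oxazaborolidine, giving poor or reversed facial selectivity in hydride delivery to C8. The fallback sets out from 30. NaBH4/CeCl3 in MeOH at −78 °C (substrate control) should give the (8R)-alcohol F6. A Mitsunobu esterification with methacrylic acid (PPh3, DIAD, toluene, 0 °C) then inverts C8 and installs the ester in one operation. It comes back at 32.

Step 12. Substitution at the hindered secondary oxygen of the β-hydroxy ester may be slow, so that silver-assisted decomposition of the allylic bromide or retro-aldol cleavage takes over. The fallback sets out from 19. NMO in MeCN (N-oxide oxidation of the allylic bromide) should give the enal F7. Reductive etherification of F7 with silyl ether 6 (isolated by omitting the acidic work-up of step 4) under BiBr3 (cat.), Et3SiH, MeCN, 0 °C should form the same allyl ether by 1,2-reduction of the mixed oxocarbenium ion. It comes back at 20.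

**Further compounds**

F1 | step 16 | (3R,6R,7R)-oxocene terminal diazoketone (C3–CH2–CO–CHN2) | C=C1CO[C@H](CC(=O)C=[N+]=[N-])/C(COC(C)=O)=C\[C@H]2OC(=O)C(CS(=O)(=O)c3ccccc3)[C@H]12
F2 | step 16 | bicyclic oxonium ylide with C10–H | C=C1C[O+]2[C@H](CC(=O)[CH-]2)/C(COC(C)=O)=C\[C@H]3OC(=O)C(CS(=O)(=O)c4ccccc4)[C@H]13
F3 | step 16 | bridged ketone with C10–H (otherwise as 26) | C=C1C[C@H]2O[C@H](CC2=O)/C(COC(C)=O)=C\[C@H]2OC(=O)C(CS(=O)(=O)c3ccccc3)[C@H]12
F4 | step 16 | trimethylsilyl enol ether of F3 | C=C1C[C@H]2O[C@H](C=C2O[Si](C)(C)C)/C(COC(C)=O)=C\[C@H]2OC(=O)C(CS(=O)(=O)c3ccccc3)[C@H]12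
F5 | step 16 | 3(2H)-furanone with C10–H (otherwise as 28) | C=C1C[C@H]2OC(=CC2=O)/C(COC(C)=O)=C\[C@H]2OC(=O)C(CS(=O)(=O)c3ccccc3)[C@H]12
F6 | step 19 | (8R)-C8 alcohol (C8 epimer of 31) | O[C@@H]1C[C@@]2(C)OC(=CC2=O)/C(COC(C)=O)=C\[C@H]2OC(=O)C(CS(=O)(=O)c3ccccc3)[C@H]12
F7 | step 12 | 2-[(2R,3R)-2-ethenyl-5-oxo-4-[(phenylsulfonyl)methyl]oxolan-3-yl]prop-2-enal | C=C[C@H]1OC(=O)C(CS(=O)(=O)c2ccccc2)[C@@H]1C(=C)C=O
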